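**Plan**
- Cuts: the cage C–O bonds at C3' and C4' (ketal, acylal lactone, orthoester) back to a spiro γ-lactone hydroxy keto ester; C5'–C6' and C4'–O by retro hetero-Diels–Alder (spiro ketene acetal + alkylidene β-keto ester); C9–C11; the δ-lactone at C1–C2 and C10–C19 (retro-[2+2]); C4–CH3.
- Enabling feature: the carbinol carbon C4 sits on C5, next to the spiro carbon C10. As a methyl ketone it can be the ketal carbon of a 1,3-dioxin-4-one (C19=C2–C3) held three atoms (O, C4, C5) from an exocyclic C10=C1 alkene. [2+2] closure gives the cyclobutane C10–C19–C2–C1 through a temporary oxolane ring C4–O–C19–C10–C5; retro-aldol cleavage of C2–C19 then leaves C10 with both arms of the δ-lactone.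
- Forward: ring B from (S)-carvone → C9 ketone → exocyclic enone → spiro α-methylene γ-lactone at C9 → dioxinone on C4 → photoadduct → tetrahydropyran ring (hetero-Diels–Alder, hydrogenation) → fragmentation to the δ-lactone → methyl addition at C4 → acid closure of the cage.
- Stereochemistry: C5 from carvone; C7 by Luche reduction; C8 by hydroboration anti to the C7 silyl ether; C9 by α-face addition; C10 by the cis-fused tether; C5'/C6' by face and endo sense of the cycloaddition; C1'/C2' by hydrogenation anti to the C6' methyl; C3'/C4' by the cage geometry.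

Key step: step 12

Remark: locants follow the meroterpenoid skeleton: ring B is C5–C10; δ-lactone C1, C2, C3(=O), O, C19; carbinol carbon C4; oxolane CH2 C11; polyketide part C1' (CH–C7'O2), C2' (CH–O), C3' (methyl ketal carbon), C4' (orthoester carbon), C5' (quaternary C–CH3), C6' (CH–CH3); β is the face of ring B that carries the C7 oxygen.
Assumption: 11, 15 and 20 are bought; the ketal epimer formed beside 18 that cannot cyclize is recycled by reheating under the conditions of step 11.

Step 1
Reactants: 1 (S)-(+)-carvone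
Product: 2 (5S)-5-acetyl-2-methylcyclohex-2-en-1-one
Conditions: OsO4 (cat.), NaIO4, 2,6-lutidine, dioxane/H2O, rt
Reagents that add atoms: sodium periodate, [Na+].[O-]I(=O)(=O)=O
Why: Lemieux–Johnson cleavage should take the electron-rich isopropenyl alkene and spare the electron-poor enone alkene, the buffered medium leaving the chiral-pool stereocenter C5 untouched.

Step 2
Reactants: 2 (5S)-5-acetyl-2-methylcyclohex-2-en-1-one
Product: 3 (5S)-2-methyl-5-(2-methyl-1,3-dioxolan-2-yl)cyclohex-2-en-1-one
Conditions: (TMSOCH2)2, TMSOTf (cat.), CH2Cl2, −78 °C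
Reagents that add atoms: 1,2-bis(trimethylsilyloxy)ethane, C[Si](C)(C)OCCO[Si](C)(C)C
Why: Silyl-transfer ketalization at low temperature should protect the saturated methyl ketone and leave the less electrophilic conjugated ketone, without enolizing C5.

Step 3
Reactants: 3 (5S)-2-methyl-5-(2-methyl-1,3-dioxolan-2-yl)cyclohex-2-en-1-one
Product: 4 (1S,5S)-2-methyl-5-(2-methyl-1,3-dioxolan-2-yl)cyclohex-2-en-1-ol
Conditions: NaBH4, CeCl3·7H2O, MeOH, −78 °C
Reagents that add atoms: none
Why: Luche 1,2-reduction with axial hydride delivery should give the cis allylic alcohol, which sets the C7 oxygen β, cis to the C5 substituent, as it does for carvone itself.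

Step 4
Reactants: 4 (1S,5S)-2-methyl-5-(2-methyl-1,3-dioxolan-2-yl)cyclohex-2-en-1-ol
Product: 5 tert-butyldimethylsilyl ether of 4
Conditions: TBSCl, imidazole, DMF, rt
Reagents that add atoms: tert-butyldimethylsilyl chloride, CC(C)(C)[Si](C)(C)Cl
Why: Standard silylation of a secondary allylic alcohol; the ether lasts to the final step and directs step 5.

Step 5
Reactants: 5 tert-butyldimethylsilyl ether of 4
Product: 6 (1S,2R,3S,5S)-3-(tert-butyldimethylsilyloxy)-2-methyl-5-(2-methyl-1,3-dioxolan-2-yl)cyclohexan-1-ol
Conditions: BH3·THF, THF, 0 °C → rt; then NaOH, H2O2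
Reagents that add atoms: hydrogen peroxide, OO
Why: Hydroboration–oxidation should place boron on the less substituted C9 and hydrogen on C8, syn to each other and anti to the allylic silyloxy group, so the C8 methyl ends up β, cis to the C7 oxygen (the C9 carbinol center is removed in step 6).

Step 6
Reactants: 6 (1S,2R,3S,5S)-3-(tert-butyldimethylsilyloxy)-2-methyl-5-(2-methyl-1,3-dioxolan-2-yl)cyclohexan-1-ol
Product: 7 (2S,3S,5R)-3-(tert-butyldimethylsilyloxy)-2-methyl-5-(2-methyl-1,3-dioxolan-2-yl)cyclohexan-1-one
Conditions: Dess–Martin periodinane, CH2Cl2, 0 °C → rt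
Reagents that add atoms: none
Why: Dess–Martin oxidation is non-basic, so the C8 center (α to the new ketone, β to the silyloxy group) should be neither epimerized nor eliminated.

Step 7
Reactants: 7 (2S,3S,5R)-3-(tert-butyldimethylsilyloxy)-2-methyl-5-(2-methyl-1,3-dioxolan-2-yl)cyclohexan-1-one
Product: 10 (2S,3S,5R)-3-(tert-butyldimethylsilyloxy)-2-methyl-6-methylidene-5-(2-methyl-1,3-dioxolan-2-yl)cyclohexan-1-one, via Mannich base 8 (not isolated), via methiodide 9 (not isolated)
Conditions: LiN(iPr)2, THF, −78 °C; CH2=NMe2+ I−, −78 → 0 °C; MeI, CH2Cl2/MeOH, rt; NaHCO3 (aq), rt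
Reagents that add atoms: N,N-dimethylmethyleneiminium iodide (Eschenmoser's salt), C=[N+](C)C.[I-]
Why: Eschenmoser methylenation: kinetic deprotonation at the unhindered C10 methylene, Mannich reaction and mild Hofmann-type elimination should give the exocyclic enone (C10=C1) without touching C8.

Step 8
Reactants: 10 (2S,3S,5R)-3-(tert-butyldimethylsilyloxy)-2-methyl-6-methylidene-5-(2-methyl-1,3-dioxolan-2-yl)cyclohexan-1-one; 11 methyl 2-(bromomethyl)acrylate
Product: 13 spiro α-methylene γ-lactone ketal (spiro at C9 with lactone oxygen β and C11 α; C10=CH2; β-dioxolanyl at C5; β-OTBS at C7; β-methyl at C8), via bromozinc alkoxide 12 (not isolated)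
Conditions: Zn (activated), THF, 50 °C; then aq NH4Cl
Reagents that add atoms: none
Why: Reformatsky-type allylation–lactonization (Dreiding–Schmidt) should add 1,2 to the C9 ketone from the α face, because the β face is shielded in either chair (by the C8 methyl, or by the C5 and C7 substituents), so C9 receives oxygen β and C11 α.

Step 9
Reactants: 13 spiro α-methylene γ-lactone ketal
Product: 14 spiro α-methylene γ-lactone methyl ketone (as 13 with a β-acetyl group at C5)
Conditions: PPTS, acetone/H2O (10:1), 55 °C
Reagents that add atoms: water, O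
Why: Mild acetal hydrolysis should free the C4 methyl ketone while the silyl ether and the allylic lactone survive.

Step 10
Reactants: 15 5-(methoxymethylene)-2,2-dimethyl-1,3-dioxane-4,6-dione
Product: 16 5-(hydroxymethylene)-2,2-dimethyl-1,3-dioxane-4,6-dione (formyl Meldrum's acid)
Conditions: 2 M HCl (aq), rt
Reagents that add atoms: water, O
Why: Hydrolysis of the vinylogous ester gives the known thermal precursor of formylketene.

Step 11
Reactants: 14 spiro α-methylene γ-lactone methyl ketone; 16 formyl Meldrum's acid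
Product: 18 dioxinone (2-methyl-4H-1,3-dioxin-4-one whose ketal carbon is C4 of the skeleton with S configuration and carries C5; otherwise as 14), via formylketene 17 (not isolated)
Conditions: toluene, 100 °C, slow addition of 16 (excess)
Reagents that add atoms: none
Why: Thermolysis of 16 releases formylketene, whose hetero-Diels–Alder [4+2] addition to the C4 ketone carbonyl gives the 1,3-dioxin-4-one; both ketal epimers should form and interconvert by cycloreversion at this temperature, and only the one drawn can cyclize in step 12.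

Step 12
Reactants: 18 dioxinone
Product: 19 photoadduct (cyclobutane C10–C19–C2–C1 cis-fused to the oxolane C4–O–C19–C10–C5 and to the 1,3-dioxan-4-one; C19 β and C1 α at C10)
Conditions: hν (300 nm), MeCN (degassed, dilute), 0 °C
Reagents that add atoms: none
Why: Direct excitation of the dioxinone gives, after intersystem crossing, a triplet whose β-carbon C19 attacks the ring carbon C10 of the exocyclic alkene in a 5-exo closure of the oxolane ring (rule of five for a 1,6-diene), and the resulting 1,4-biradical collapses to the cyclobutane by forming the C1–C2 bond, giving the straight [2+2] adduct. The closest known reaction type is the intramolecular de Mayo-type photocycloaddition of 1,3-dioxin-4-ones with tethered alkenes, followed later by retro-aldol fragmentation. The oxolane can only be cis-fused to ring B, so C19 is delivered to the β face of C10 (the face of the C5 substituent) and the quaternary center C10 is set by C5 through the temporary C4–O–C19 tether; C19, C2 and the ketal carbon are fixed by the cis ring fusions and are transient. The step needs straight rather than crossed addition, which the three-atom tether secures, and it needs the α-methylene lactone to stay out of the reaction, which irradiation at 300 nm without a triplet sensitizer secures because only the dioxinone absorbs there. Only the ketal epimer drawn can bring C2 over C1; the other should be recovered unchanged.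

Step 13
Reactants: 20 methyl 4,4-dimethoxy-3-oxopentanoate; 21 acetaldehyde
Product: 22 methyl (Z)-2-ethylidene-4,4-dimethoxy-3-oxopentanoate (formed with its E isomer)
Conditions: piperidine (cat.), AcOH (cat.), 4 Å MS, CH2Cl2, −10 → 0 °C
Reagents that add atoms: none
Why: Knoevenagel condensation gives an alkylidene β-keto ester, an electron-poor 1-oxadiene; the E/Z isomers should equilibrate and only the Z isomer (methyl trans to the ketone) can adopt the s-cis oxadiene used in step 14.

Step 14
Reactants: 19 photoadduct; 22 methyl (Z)-2-ethylidene-4,4-dimethoxy-3-oxopentanoate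
Product: 24 cycloadduct (2-triethylsilyloxy-3,4-dihydro-2H-pyran orthoester: C4' bears OSiEt3, the oxolane oxygen and the pyran oxygen; C5' methyl and C6' methyl cis; C1'=C2' double bond carrying CO2Me and the dimethyl ketal carbon), via silyl ketene acetal 23 (not isolated)
Conditions: Et3SiH, RhCl(PPh3)3 (cat.), toluene, 50 °C; then 22, 25 → 60 °C
Reagents that add atoms: triethylsilane, CC[SiH](CC)CC
Why: 1,4-Hydrosilylation of the α-methylene lactone makes the tetrasubstituted cyclic ketene silyl acetal regiospecifically and without base, and its inverse-electron-demand hetero-Diels–Alder reaction with 22 should take place on the face of the oxolene ring turned away from quaternary C10, with the bulky spiro ring exo, which sets C5' (methyl cis to C10) and C6' (methyl cis to the C5' methyl) and makes C4' the orthoester carbon.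

Step 15
Reactants: 24 cycloadduct
Product: 25 tetrahydropyran silyl orthoester (H at C1' and C2' cis to each other and trans to the C5' and C6' methyl groups)
Conditions: H2 (50 bar), Rh/Al2O3 (5%), EtOAc, rt
Reagents that add atoms: none
Why: Heterogeneous cis-hydrogenation of the enol-ether acrylate double bond should occur from the face opposite the pseudoaxial C6' methyl and the axial silyloxy group, setting C1' and C2' so that the ester and the ketal carbon are cis to the two methyl groups.

Step 16
Reactants: 25 tetrahydropyran silyl orthoester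
Product: 28 δ-lactone methyl ketone (spiro δ-lactone at C10, β-acetyl at C5, spiro γ-lactone at C9 with quaternary C5', free C2' hydroxyl, C7' methyl ester, C3' dimethyl ketal, C7 OTBS), via keto aldehyde 26 (not isolated), via hydroxy ester 27 (not isolated)
Conditions: NaBH4, K2CO3 (cat.), MeOH, −20 → 0 °C; AcOH; then PPTS (cat.), CH2Cl2, rt
Reagents that add atoms: none
Why: Methanolysis of the dioxanone releases the C4 ketone and a cyclobutanol alkoxide that cleaves the C2–C19 bond by retro-aldol reaction (de Mayo fragmentation); borohydride should reduce the neopentyl aldehyde before it can undergo aldol reaction with the methyl ketone, the C19 alcohol lactonizes onto the C3 methyl ester, and methanolysis of the silyl orthoester returns the spiro γ-lactone and the free C2' hydroxyl, with no stereocenter formed.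

Step 17
Reactants: 28 δ-lactone methyl ketone
Product: 29 tertiary alcohol (as 28 with C(CH3)2OH at C5)
Conditions: MeLi, CeCl3 (anhydrous), THF, −78 °C
Reagents that add atoms: methyllithium, [Li]C
Why: Organocerium addition: the weakly basic methylcerium reagent should add to the methyl ketone faster than to the lactones and the hindered ester, and without enolization; no stereocenter is formed.

Step 18
Reactants: 29 tertiary alcohol
Product: 31 chermebilaene B, via trihydroxy keto ester 30 (not isolated)
Conditions: aq HF, MeCN, 0 °C → rt; then CSA (cat.), 5 Å MS, benzene, 50 °C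
Reagents that add atoms: water, O
Why: After desilylation and ketal hydrolysis, acid-catalysed cage closure should proceed by addition of the C2' hydroxyl to the γ-lactone carbonyl (six-membered ring), addition of the hemiorthoester hydroxyl to the C3' ketone (dioxolane), and lactonization of the hemiketal hydroxyl onto the C7' ester with loss of methanol to the sieves; C3' and C4' are dictated by the cis-fused cage, which can form only from the C1'/C2' configuration set in step 15.

**Compound list**
1 | (S)-(+)-carvone | CC1=CC[C@@H](CC1=O)C(C)=C | starting material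
2 | (5S)-5-acetyl-2-methylcyclohex-2-en-1-one | CC1=CC[C@@H](CC1=O)C(C)=O | intermediate
3 | (5S)-2-methyl-5-(2-methyl-1,3-dioxolan-2-yl)cyclohex-2-en-1-one | CC1=CC[C@@H](CC1=O)C2(C)OCCO2 | intermediate
4 | (1S,5S)-2-methyl-5-(2-methyl-1,3-dioxolan-2-yl)cyclohex-2-en-1-ol | CC1=CC[C@@H](C[C@@H]1O)C2(C)OCCO2 | intermediate
5 | tert-butyldimethylsilyl ether of 4 | CC1=CC[C@@H](C[C@@H]1O[Si](C)(C)C(C)(C)C)C2(C)OCCO2 | intermediate
6 | (1S,2R,3S,5S)-3-(tert-butyldimethylsilyloxy)-2-methyl-5-(2-methyl-1,3-dioxolan-2-yl)cyclohexan-1-ol | C[C@H]1[C@@H](O[Si](C)(C)C(C)(C)C)C[C@@H](C2(C)OCCO2)C[C@@H]1O | intermediate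
7 | (2S,3S,5R)-3-(tert-butyldimethylsilyloxy)-2-methyl-5-(2-methyl-1,3-dioxolan-2-yl)cyclohexan-1-one | C[C@H]1[C@@H](O[Si](C)(C)C(C)(C)C)C[C@@H](C2(C)OCCO2)CC1=O | intermediate
8 | Mannich base: 6-(dimethylaminomethyl) derivative of 7, trans to the dioxolanyl group (not isolated) | C[C@H]1[C@@H](O[Si](C)(C)C(C)(C)C)C[C@@H](C2(C)OCCO2)[C@H](CN(C)C)C1=O | intermediate
9 | methiodide of 8 (not isolated) | C[C@H]1[C@@H](O[Si](C)(C)C(C)(C)C)C[C@@H](C2(C)OCCO2)[C@H](C[N+](C)(C)C)C1=O.[I-] | intermediate
10 | (2S,3S,5R)-3-(tert-butyldimethylsilyloxy)-2-methyl-6-methylidene-5-(2-methyl-1,3-dioxolan-2-yl)cyclohexan-1-one | C[C@H]1[C@@H](O[Si](C)(C)C(C)(C)C)C[C@@H](C2(C)OCCO2)C(=C)C1=O | intermediate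
11 | methyl 2-(bromomethyl)acrylate | COC(=O)C(=C)CBr | starting material
12 | bromozinc alkoxide of the C9 adduct (not isolated) | C[C@H]1[C@@H](O[Si](C)(C)C(C)(C)C)C[C@@H](C2(C)OCCO2)C(=C)[C@]1(O[Zn]Br)CC(=C)C(=O)OC | intermediate
13 | spiro α-methylene γ-lactone ketal (C9: O β, C11 α) | C[C@H]1[C@@H](O[Si](C)(C)C(C)(C)C)C[C@@H](C3(C)OCCO3)C(=C)[C@]12CC(=C)C(=O)O2 | intermediate
14 | spiro α-methylene γ-lactone methyl ketone | C[C@H]1[C@@H](O[Si](C)(C)C(C)(C)C)C[C@@H](C(C)=O)C(=C)[C@]12CC(=C)C(=O)O2 | intermediate
15 | 5-(methoxymethylene)-2,2-dimethyl-1,3-dioxane-4,6-dione | COC=C1C(=O)OC(C)(C)OC1=O | starting material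
16 | 5-(hydroxymethylene)-2,2-dimethyl-1,3-dioxane-4,6-dione | OC=C1C(=O)OC(C)(C)OC1=O | intermediate
17 | formylketene (not isolated) | O=CC=C=O | intermediate
18 | dioxinone (ketal carbon C4, S) | C[C@H]1[C@@H](O[Si](C)(C)C(C)(C)C)C[C@@H]([C@@]3(C)OC=CC(=O)O3)C(=C)[C@]12CC(=C)C(=O)O2 | intermediate
19 | photoadduct (cyclobutane C10–C19–C2–C1; C19 β at C10) | C[C@H]1[C@@H](O[Si](C)(C)C(C)(C)C)C[C@H]2[C@@]3(C)O[C@@H]4[C@H](C(=O)O3)C[C@]24[C@]15CC(=C)C(=O)O5 | intermediate
20 | methyl 4,4-dimethoxy-3-oxopentanoate | COC(=O)CC(=O)C(C)(OC)OC | starting material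
21 | acetaldehyde | CC=O | starting material
22 | methyl (Z)-2-ethylidene-4,4-dimethoxy-3-oxopentanoate | C/C=C(\C(=O)OC)C(=O)C(C)(OC)OC | intermediate
23 | triethylsilyl ketene acetal of the spiro lactone (not isolated) | C[C@H]1[C@@H](O[Si](C)(C)C(C)(C)C)C[C@H]2[C@@]3(C)O[C@@H]4[C@H](C(=O)O3)C[C@]24[C@]15CC(C)=C(O[Si](CC)(CC)CC)O5 | intermediate
24 | cycloadduct (dihydropyran silyl orthoester) | C[C@H]1[C@@H](O[Si](C)(C)C(C)(C)C)C[C@H]2[C@@]3(C)O[C@@H]4[C@H](C(=O)O3)C[C@]24[C@]15C[C@]6(C)[C@@H](C)C(C(=O)OC)=C(C(C)(OC)OC)O[C@]6(O[Si](CC)(CC)CC)O5 | intermediate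
25 | tetrahydropyran silyl orthoester | C[C@H]1[C@@H](O[Si](C)(C)C(C)(C)C)C[C@H]2[C@@]3(C)O[C@@H]4[C@H](C(=O)O3)C[C@]24[C@]15C[C@]6(C)[C@@H](C)[C@@H](C(=O)OC)[C@@H](C(C)(OC)OC)O[C@]6(O[Si](CC)(CC)CC)O5 | intermediate
26 | keto aldehyde (C19 aldehyde, C3 methyl ester; not isolated) | C[C@H]1[C@@H](O[Si](C)(C)C(C)(C)C)C[C@@H](C(C)=O)[C@](C=O)(CCC(=O)OC)[C@]12C[C@@](C)(C(=O)O2)[C@@H](C)[C@@H](C(=O)OC)[C@H](O)C(C)(OC)OC | intermediate
27 | hydroxy ester (C19 alcohol; not isolated) | C[C@H]1[C@@H](O[Si](C)(C)C(C)(C)C)C[C@@H](C(C)=O)[C@](CO)(CCC(=O)OC)[C@]12C[C@@](C)(C(=O)O2)[C@@H](C)[C@@H](C(=O)OC)[C@H](O)C(C)(OC)OC | intermediate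
28 | δ-lactone methyl ketone | C[C@H]1[C@@H](O[Si](C)(C)C(C)(C)C)C[C@@H](C(C)=O)[C@]2(CCC(=O)OC2)[C@]12C[C@@](C)(C(=O)O2)[C@@H](C)[C@@H](C(=O)OC)[C@H](O)C(C)(OC)OC | intermediate
29 | tertiary alcohol | C[C@H]1[C@@H](O[Si](C)(C)C(C)(C)C)C[C@@H](C(C)(C)O)[C@]2(CCC(=O)OC2)[C@]12C[C@@](C)(C(=O)O2)[C@@H](C)[C@@H](C(=O)OC)[C@H](O)C(C)(OC)OC | intermediate
30 | trihydroxy keto ester (not isolated) | C[C@H]1[C@@H](O)C[C@@H](C(C)(C)O)[C@]2(CCC(=O)OC2)[C@]12C[C@@](C)(C(=O)O2)[C@@H](C)[C@@H](C(=O)OC)[C@H](O)C(C)=O | intermediate
31 | chermebilaene B | C[C@H]1[C@@H](O)C[C@@H](C(C)(C)O)[C@]2(CCC(=O)OC2)[C@]12C[C@]1(C)[C@@H](C)[C@H]3C(=O)O[C@@]4(C)O[C@@]1(O[C@@H]34)O2 | target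

Total step count: 18. Longest linear sequence: 16 steps (steps 1–9, 11, 12, 14–18).

**Steps most likely to fail**

1. Step 15. The tetrasubstituted, ketal-flanked double bond may not take up hydrogen, or hydrogen may be delivered to the methyl-bearing face. The fallback sets out from 24 and comes back at 28; it gives up the orthoester ring and sets the two centers on the open chain under catalyst control. Mild hydrolysis (AcOH, THF/H2O, 0 °C) collapses the silyl orthoester to the spirolactone β-keto ester F1, whose C1' epimers equilibrate through the enol. Asymmetric transfer hydrogenation with dynamic kinetic resolution [RuCl(p-cymene)(TsDPEN), HCO2H/Et3N, ligand enantiomer chosen for the required C2' carbinol] should then give the anti hydroxy ester F2. F2 is submitted to the conditions of step 16 and gives 28.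

2. Step 18. The protic equilibrium may stop at partly cyclized material, or the β-hydroxy ester may dehydrate before the cage closes. The fallback sets out from 29 and comes back at 31; it drives the closure by silyl transfer instead of a protic equilibrium. Silylation (TMSOTf, 2,6-lutidine, CH2Cl2, −78 °C) gives the bis(trimethylsilyl) ether F4. TMSOTf (1.1 equiv, CH2Cl2, −78 → −20 °C) ionizes the dimethyl ketal; the lactone carbonyl oxygen, the C2' silyl ether and finally the ester carbonyl (with loss of its methyl group) should capture the cations in turn, giving the silylated cage F5 (silyl-transfer ketalization and orthoester formation with irreversible loss of volatile by-products). HF·pyridine in MeCN then gives 31.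

3. Step 17. The methyl nucleophile may also add to the δ-lactone, or base-induced retro-aldol cleavage may occur at C1'–C2'. The fallback sets out from 28 and comes back at 29. Wittig methylenation (Ph3PCH3Br, KOtBu, THF, 0 °C) should convert only the ketone into the isopropenyl compound F3. Mukaiyama hydration [Co(acac)2 (cat.), PhSiH3, O2, iPrOH] should then add water with Markovnikov orientation through the tertiary radical and give 29.

Further compounds
F1 | step 15 | spirolactone β-keto ester (photoadduct part intact, C1' epimers) | C[C@H]1[C@@H](O[Si](C)(C)C(C)(C)C)C[C@H]2[C@@]3(C)O[C@@H]4[C@H](C(=O)O3)C[C@]24[C@]15C[C@@](C)(C(=O)O5)[C@@H](C)C(C(=O)OC)C(=O)C(C)(OC)OC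
F2 | step 15 | anti hydroxy ester (photoadduct part intact) | C[C@H]1[C@@H](O[Si](C)(C)C(C)(C)C)C[C@H]2[C@@]3(C)O[C@@H]4[C@H](C(=O)O3)C[C@]24[C@]15C[C@@](C)(C(=O)O5)[C@@H](C)[C@@H](C(=O)OC)[C@H](O)C(C)(OC)OC
F3 | step 17 | isopropenyl compound (28 with C(CH3)=CH2 at C5) | C[C@H]1[C@@H](O[Si](C)(C)C(C)(C)C)C[C@@H](C(C)=C)[C@]2(CCC(=O)OC2)[C@]12C[C@@](C)(C(=O)O2)[C@@H](C)[C@@H](C(=O)OC)[C@H](O)C(C)(OC)OC
F4 | step 18 | bis(trimethylsilyl) ether of 29 | C[C@H]1[C@@H](O[Si](C)(C)C(C)(C)C)C[C@@H](C(C)(C)O[Si](C)(C)C)[C@]2(CCC(=O)OC2)[C@]12C[C@@](C)(C(=O)O2)[C@@H](C)[C@@H](C(=O)OC)[C@H](O[Si](C)(C)C)C(C)(OC)OC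
F5 | step 18 | silylated cage (31 with C7 OTBS and C4 OTMS) | C[C@H]1[C@@H](O[Si](C)(C)C(C)(C)C)C[C@@H](C(C)(C)O[Si](C)(C)C)[C@]2(CCC(=O)OC2)[C@]12C[C@]1(C)[C@@H](C)[C@H]3C(=O)O[C@@]4(C)O[C@@]1(O[C@@H]34)O2
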